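**Strategy.** The cyclohexene ring (C1 CH–O‑acyl, C2 CH2, C3 =CH, C4 =C(CH3), C5 CH–CH2OAr, C6 C(CH3)2) is cut at C2–C3 and C5–C6 into two isoprene-derived C5 units. A one-pot (3+3) annulation makes both bonds. The dianion of an allylic hydroxy sulfone is alkylated by (R)-3,3-dimethylglycidyl tosylate (C2–C3). Titanocene(III) then opens the epoxide to the C6 radical, which closes 6-endo onto the alkene (C5–C6) and expels the sulfonyl radical, fixing C3=C4. The step exploits the C1 oxygen next to the gem-dimethyl carbon C6 (a latent epoxide) and the allylic C3 of the ring alkene. Mitsunobu etherification with umbelliferone and acylation follow.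

Key step: step 4

Remark on the chemistry: the minor (Z)-isomer and regioisomers carried from step 1 are assumed to be removable by crystallisation of sulfone 4. The target is the cis isomer (1R,5S).

**Step 1**
Reactants: 1 isoprene
Product: 2 (2E)-4-chloro-3-methylbut-2-en-1-yl acetate
Conditions: t-BuOCl, AcOH, 15 °C; then TsOH (cat.), AcOH, rt; distil
Reagents that add atoms: tert-butyl hypochlorite, CC(C)(C)OCl; acetic acid, CC(=O)O
Why: Electrophilic 1,4-chloroacetoxylation of the diene, in which Cl+ adds to the CH2 next to the methyl-bearing carbon to give the tertiary allyl cation, and acid equilibration should convert the tertiary (1,2-) acetate into the primary (E)-allylic acetate.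

**Step 2**
Reactants: 2 (2E)-4-chloro-3-methylbut-2-en-1-yl acetate
Product: 4 (2E)-3-methyl-4-(4-methylbenzenesulfonyl)but-2-en-1-ol, via sulfone acetate 3 (not isolated)
Conditions: TolSO2Na, DMF, 50 °C; then K2CO3 (cat.), MeOH, 0 °C → rt; recrystallise
Reagents that add atoms: sodium p-toluenesulfinate, Cc1ccc(cc1)S(=O)[O-].[Na+]
Why: SN2 S-alkylation of the sulfinate by the primary allylic chloride followed by Zemplén-type methanolysis of the acetate, which is much faster than any base-induced 1,4-elimination; the alkene geometry is untouched.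

**Step 3**
Reactants: 5 3-methylbut-2-en-1-ol (prenol)
Product: 7 [(2R)-3,3-dimethyloxiran-2-yl]methyl 4-methylbenzenesulfonate, via epoxy alcohol 6 (not isolated)
Conditions: Ti(OiPr)4 (5 mol%), D-(−)-DIPT (7 mol%), t-BuOOH, 4 Å MS, CH2Cl2, −20 °C; then P(OMe)3; Et3N, DMAP (cat.), TsCl, −10 °C
Reagents that add atoms: tert-butyl hydroperoxide, CC(C)(C)OO; p-toluenesulfonyl chloride, Cc1ccc(cc1)S(Cl)(=O)=O
Why: Katsuki–Sharpless asymmetric epoxidation of the primary allylic alcohol, where D-(−)-tartrate should give the (2R)-epoxide, with in situ tosylation because the small epoxy alcohol is water-soluble.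

**Step 4**
Reactants: 4 (2E)-3-methyl-4-(4-methylbenzenesulfonyl)but-2-en-1-ol; 7 [(2R)-3,3-dimethyloxiran-2-yl]methyl 4-methylbenzenesulfonate
Product: 9 (1R,5S)-5-(hydroxymethyl)-4,6,6-trimethylcyclohex-3-en-1-ol, via epoxy sulfone 8 (not isolated)
Conditions: n-BuLi (2.05 equiv), THF, −78 °C; 7, −78 → 0 °C; then collidine·HCl (1.1 equiv), slow addition of Cp2TiCl (2.5 equiv, from Cp2TiCl2/Mn, THF), rt; 1 M HCl
Reagents that add atoms: none
Why: Proposed new method: the O,C-dilithio derivative of 4 should be alkylated at the sulfonyl-bearing carbon by the primary tosylate of 7 (SN2) to give 8, after which Cp2TiCl opens the epoxide by single-electron transfer at the tertiary carbon, the β-titanoxy tertiary radical adds to the CH terminus of the trisubstituted alkene, and the resulting tertiary radical ejects the p-toluenesulfonyl radical. The closest known reaction types are the Julia-type alkylation of allyl sulfone anions, the Nugent–RajanBabu titanocene(III) epoxypolyene radical cyclization and radical allylation with allyl sulfones (SH2′); the telescoped sequence with sulfonyl expulsion as the terminating event is the untested part. The ring closes in the 6-endo-trig mode, which should beat 5-exo because the internal alkene carbon is fully substituted and the attacking radical is tertiary. The new stereocentre (CH–CH2OH) is controlled by the Sharpless-derived carbinol centre through a chair transition state with the O–Ti group equatorial and the (E)-alkene placing CH2O equatorial, which gives the cis-1,3 relation, and the carbinol C–O bond is never broken. The step is convergent in the sulfonyl-bearing carbon, since both epimers of 8 lose that centre and give the same alkene, whose endocyclic position is dictated by the leaving group. It needs C- over O-alkylation (the carbanion is far more nucleophilic), epoxide opening toward the tertiary radical, and cyclization faster than radical reduction, which slow addition of Ti(III) should secure.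

**Step 5**
Reactants: 9 (1R,5S)-5-(hydroxymethyl)-4,6,6-trimethylcyclohex-3-en-1-ol; 10 umbelliferone (7-hydroxy-2H-chromen-2-one)
Product: 11 7-{[(1S,5R)-5-hydroxy-2,6,6-trimethylcyclohex-2-en-1-yl]methoxy}-2H-chromen-2-one
Conditions: PPh3, DIAD (slow addition), THF, 0 °C → rt
Reagents that add atoms: none
Why: Mitsunobu etherification, in which the primary alcohol is activated as the alkoxyphosphonium salt and displaced by the acidic phenol (SN2 at CH2, no stereocentre involved) while the secondary alcohol next to the quaternary carbon should stay untouched.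

**Step 6**
Reactants: 11 7-{[(1S,5R)-5-hydroxy-2,6,6-trimethylcyclohex-2-en-1-yl]methoxy}-2H-chromen-2-one; 12 3-methylbutanoyl chloride
Product: 13 (1R,5S)-4,6,6-trimethyl-5-{[(2-oxo-2H-chromen-7-yl)oxy]methyl}cyclohex-3-en-1-yl 3-methylbutanoate
Conditions: pyridine, DMAP (cat.), CH2Cl2, 0 °C → rt
Reagents that add atoms: none
Why: DMAP-catalysed acyl transfer to the equatorial secondary alcohol, with retention at the carbinol carbon because its C–O bond is not broken; the coumarin lactone and the alkene are inert.

**Compound list**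
1 | isoprene (2-methylbuta-1,3-diene) | CC(=C)C=C | starting material
2 | (2E)-4-chloro-3-methylbut-2-en-1-yl acetate | ClC/C(C)=C/COC(C)=O | intermediate
3 | (2E)-3-methyl-4-(4-methylbenzenesulfonyl)but-2-en-1-yl acetate | Cc1ccc(cc1)S(=O)(=O)C/C(C)=C/COC(C)=O | intermediate
4 | (2E)-3-methyl-4-(4-methylbenzenesulfonyl)but-2-en-1-ol | Cc1ccc(cc1)S(=O)(=O)C/C(C)=C/CO | intermediate
5 | 3-methylbut-2-en-1-ol (prenol) | CC(C)=CCO | starting material
6 | [(2R)-3,3-dimethyloxiran-2-yl]methanol | OC[C@H]1OC1(C)C | intermediate
7 | [(2R)-3,3-dimethyloxiran-2-yl]methyl 4-methylbenzenesulfonate | Cc1ccc(cc1)S(=O)(=O)OC[C@H]1OC1(C)C | intermediate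
8 | (2E)-5-[(2R)-3,3-dimethyloxiran-2-yl]-3-methyl-4-(4-methylbenzenesulfonyl)pent-2-en-1-ol (both C4 epimers) | Cc1ccc(cc1)S(=O)(=O)C(C[C@H]1OC1(C)C)/C(C)=C/CO | intermediate
9 | (1R,5S)-5-(hydroxymethyl)-4,6,6-trimethylcyclohex-3-en-1-ol | CC1=CC[C@@H](O)C(C)(C)[C@H]1CO | intermediate
10 | umbelliferone (7-hydroxy-2H-chromen-2-one) | Oc1ccc2ccc(=O)oc2c1 | starting material
11 | 7-{[(1S,5R)-5-hydroxy-2,6,6-trimethylcyclohex-2-en-1-yl]methoxy}-2H-chromen-2-one | CC1=CC[C@@H](O)C(C)(C)[C@H]1COc1ccc2ccc(=O)oc2c1 | intermediate
12 | 3-methylbutanoyl chloride | CC(C)CC(Cl)=O | starting material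
13 | (1R,5S)-4,6,6-trimethyl-5-{[(2-oxo-2H-chromen-7-yl)oxy]methyl}cyclohex-3-en-1-yl 3-methylbutanoate | CC1=CC[C@@H](OC(=O)CC(C)C)C(C)(C)[C@H]1COc1ccc2ccc(=O)oc2c1 | target

Total step count: 6. Longest linear sequence: 5 steps (steps 1, 2, 4, 5, 6).

**Steps most likely to fail**

1. Step 4 (Proposed new method). The tertiary radical may be reduced or lose a β-hydrogen before it cyclizes, and 5-exo closure can compete. Facial control may also be eroded by the sulfonyl-bearing stereocentre, or the alkylation with the tosylate may be sluggish. The fallback uses known chemistry only, sets out from 4 and 7 and returns at 9. The alkylation is run alone (n-BuLi, THF, then 7) and 8 is isolated. Reductive desulfonylation (Na/Hg, Na2HPO4, MeOH, −20 °C) should give (2E)-5-[(2R)-3,3-dimethyloxiran-2-yl]-3-methylpent-2-en-1-ol F1. Acetylation (Ac2O, pyridine) gives (2E)-5-[(2R)-3,3-dimethyloxiran-2-yl]-3-methylpent-2-en-1-yl acetate F2. The classical Lewis-acid epoxy-olefin cyclization (ZrCl4 or SnCl4, CH2Cl2, low temperature) then gives [(1S,5R)-5-hydroxy-2,6,6-trimethylcyclohex-2-en-1-yl]methyl acetate F3, from which the exocyclic-alkene isomer is separated. Methanolysis (K2CO3, MeOH) leads back to 9.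

2. Step 5. The 1,4-diol may close to the bridged tetrahydrofuran by intramolecular etherification, and substitution at the β-branched primary carbon may be slow. The fallback sets out from 9 and returns at 13. Exhaustive acylation with 12 (pyridine, DMAP) gives [(1S,5R)-2,6,6-trimethyl-5-(3-methylbutanoyloxy)cyclohex-2-en-1-yl]methyl 3-methylbutanoate F4. Selective methanolysis of the unhindered primary ester (K2CO3, MeOH, 0 °C) gives (1R,5S)-5-(hydroxymethyl)-4,6,6-trimethylcyclohex-3-en-1-yl 3-methylbutanoate F5. With the secondary oxygen already blocked, Mitsunobu etherification of F5 with 10 (PPh3, DIAD, THF) gives 13 directly.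

3. Step 1. Capture of the allyl cation at the tertiary position and formation of the (Z)-isomer may leave a mixture that cannot be fully equilibrated or separated. The fallback sets out from 5 and returns at 2. Acetylation (Ac2O, pyridine) gives 3-methylbut-2-en-1-yl acetate F6. Allylic oxidation of the (E)-methyl group (SeO2 cat., t-BuOOH, CH2Cl2) gives (2E)-4-hydroxy-3-methylbut-2-en-1-yl acetate F7. Chlorination without allylic transposition (MsCl, LiCl, 2,4,6-collidine, DMF, 0 °C) gives 2.

**Further compounds**
F1 | step 4 | (2E)-5-[(2R)-3,3-dimethyloxiran-2-yl]-3-methylpent-2-en-1-ol | OC/C=C(\C)CC[C@H]1OC1(C)C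
F2 | step 4 | (2E)-5-[(2R)-3,3-dimethyloxiran-2-yl]-3-methylpent-2-en-1-yl acetate | CC(=O)OC/C=C(\C)CC[C@H]1OC1(C)C
F3 | step 4 | [(1S,5R)-5-hydroxy-2,6,6-trimethylcyclohex-2-en-1-yl]methyl acetate | CC1=CC[C@@H](O)C(C)(C)[C@H]1COC(C)=O
F4 | step 5 | [(1S,5R)-2,6,6-trimethyl-5-(3-methylbutanoyloxy)cyclohex-2-en-1-yl]methyl 3-methylbutanoate | CC1=CC[C@@H](OC(=O)CC(C)C)C(C)(C)[C@H]1COC(=O)CC(C)C
F5 | step 5 | (1R,5S)-5-(hydroxymethyl)-4,6,6-trimethylcyclohex-3-en-1-yl 3-methylbutanoate | CC1=CC[C@@H](OC(=O)CC(C)C)C(C)(C)[C@H]1CO
F6 | step 1 | 3-methylbut-2-en-1-yl acetate | CC(C)=CCOC(C)=O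
F7 | step 1 | (2E)-4-hydroxy-3-methylbut-2-en-1-yl acetate | OC/C(C)=C/COC(C)=O
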